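(The constants are those of an exercise; no experiment stands behind them.)

The precatalyst frees catalyst with a half-life of 96.7 min, longer than the 80 min run.

    starting material + free catalyst → catalyst intermediate A (k1 = 1.5 × 10⁵ M⁻¹ h⁻¹)
    reagent + catalyst intermediate A ⇌ catalyst intermediate B (K2 = 870 M⁻¹, k2 = 1.2 × 10⁵ M⁻¹ h⁻¹)
    catalyst intermediate B → catalyst intermediate C (k3 = 11 h⁻¹)
    catalyst intermediate C ⇌ free catalyst + target (K4 = 0.61 M, k4 = 36 h⁻¹)
    precatalyst → free catalyst (k5 = 0.43 h⁻¹)
    starting material + target → side product (k6 = 85 M⁻¹ h⁻¹)

all flasks: precatalyst 0.32 mM
- ash: starting material 10 mM; reagent 12.0 mM; a single well-mixed tank run continuously and read at steady state, 80 min in it on average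
- cedar: starting material 10 mM; reagent 12.0 mM (fed, over 40.0 min); all but reagent at the start; reagent goes in evenly over 40.0 min, the run ends at 80 min; time 80 min
- birch: starting material 10 mM; reagent 12.0 mM; a closed flask charged with all of it at once and left for 80 min; time 80 min
- elm: starting material 10 mM (fed, over 40.0 min); reagent 12.0 mM; all but starting material at the start; starting material goes in evenly over 40.0 min, the run ends at 80 min; time 80 min

- in percentages every species weighs as the starting material in it: one side product counts as two
- the stated concentrations are those of everything mixed, before any reaction; amounts are the same in each set-up
- the feed brings no volume worth counting
- run time (cedar): 80 min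

- the set-up with the highest amount of target at the outlet or at the end, in percent of the starting material put in ("none" if the first two lie within 2 percentage points) (ash / cedar / birch / elm / none)
- amount of target at the outlet or at the end, in percent of the starting material put in, ash
- amount of target at the outlet or at the end, in percent of the starting material put in, cedar
- amount of target at the outlet or at the end, in percent of the starting material put in, birch
- amount of target at the outlet or at the end, in percent of the starting material put in, elm

1. Once the round flows steadily, each step passes the same flow, so target forms at the rate of the step from catalyst intermediate B to catalyst intermediate C, 11 h⁻¹ times [catalyst intermediate B]. This gives [catalyst intermediate C]/[catalyst intermediate B] = 0.306, the ratio of the two rate constants.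

2. The reagent step is quick against that flow, so [catalyst intermediate A]/[catalyst intermediate B] = 0.0958, taking reagent at its charge. Free catalyst stands lower still, at 0.00733 of catalyst intermediate B. Catalyst intermediate B is therefore the resting state, with 71.0% of the working catalyst.

3. By 80 min, 43.6% of the catalyst is activated. Integrating the activated fraction over the run gives the run time minus that fraction divided by the activation constant. This is the active time, the average time a charged catalyst has spent in the round: 19.1 min.

4. Gross target is the rate constant times the resting share, the catalyst charge and the active time: 0.796 mM. This is small against the charge, so this reckoning takes [starting material] at 10 mM.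

5. Target then decays pseudo-first-order at 0.850 h⁻¹. Integrating the growing making rate against that decay leaves 0.555 mM. This reckoning gives birch 5.55%.

6. The feeds of cedar and elm last through a quarter of the active time; this reckoning leaves them out and carries the birch figure over: cedar 5.55%, elm 5.55%.

7. In ash, the tank keeps an active share of 36.4%, so the active time is 29.2 min, longer than in birch. Decay at the same rate divides the target in ash by one plus 1.13, which gives 0.569 mM, or 5.69%. The gap to birch is 0.14 percentage points, under the margin, so this reckoning names no winner.

The forecast, a little apart from these figures, gave 5.8% for ash, 5.4% for cedar, 5.6% for birch and 5.9% for elm, with best none, on the ground that “the feeding or tank differences shift yields by only a few tenths of a point”.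

The simulation gives 6.11% for ash, 5.43% for cedar, 5.49% for birch and 5.52% for elm, with best none.

Cedar at 80.0 min still holds 56.4% of its catalyst as precatalyst, whose half-life of 96.7 min is far longer than the 3.8 min half-life of catalyst intermediate B. Target plus half the side product, the gross target, reads 7.51% there, against 7.96% reckoned. The cedar flask read at 3.0 h has an active time of 78.9 min, so its gross target reckons at 32.8% and reads 31.7%, with 18.3% standing as target.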